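**Retrosynthetic overview**
- The target comes from its dioxolane-protected furyl ketone; the only ring that has to be built is the 4-hydroxy-3-methylfuran-2(5H)-one, and it is closed last.
- Key disconnection: C2–C3 and C4–C5 of the furanone, made together by an anionic [3+2] union of an (E)-enol phenyl carbonate (C5–O1–C2, lithiated at C5, i.e. polarity reversal of an acyl-level carbon) with methyl(trimethylsilyl)ketene (C3–C4).
- Enabling feature: the enol-ester triad C5–O1–C2(=O) of the furanone ring. As an aryl carbonate, its C=O directs lithiation of the vinylic C5–H and is then itself the acceptor carbon C2; the exocyclic C5=C bond carries the E geometry through.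
- The enol carbonate comes from an (E)-alkenylboronate (B→O with retention). The boronate comes from a Negishi union at the 1,1-disubstituted alkene: an alkylzinc from (S)-β-citronellene (ozonolysis, iodide, cross-metathesis) and a vinyl triflate from 6-methylhept-5-en-2-one (SeO2 oxidation, 3-acetylfuran enolate alkylation, ketal).
- Ring order: furan (bought in 3-acetylfuran), dioxolane (temporary, step 8), furanone (step 12); the stereocentre comes from citronellene.

Key step: step 12

Remark: ring atoms are numbered O1, C2(=O), C3(Me), C4(OH), C5; the SMILES fixes the exocyclic C5=C bond as E (chain cis to C4, trans to O1), taken here to be the less stable isomer, so the route sets it by retention and avoids a free enol at C5.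

**Step 1**
Reactants: 1 (S)-β-citronellene [(3S)-3,7-dimethylocta-1,6-diene]
Product: 3 (4S)-4-methylhex-5-en-1-ol, via (4S)-4-methylhex-5-enal 2 (not isolated)
Conditions: O3 (1 equiv), CH2Cl2/MeOH, −78 °C, Sudan III end-point; then NaBH4, −78 → 0 °C
Reagents that add atoms: ozone, [O-][O+]=O
Why: the electron-rich trisubstituted alkene should be ozonised much faster than the vinyl group, and borohydride reduces the aldehyde in the same flask without touching the stereocentre (chemoselective ozonolysis with reductive work-up).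

**Step 2**
Reactants: 3 (4S)-4-methylhex-5-en-1-ol
Product: 4 (3S)-6-iodo-3-methylhex-1-ene
Conditions: I2, PPh3, imidazole, CH2Cl2, 0 °C → rt
Reagents that add atoms: iodine, II
Why: Appel-type iodination of a primary alcohol by SN2 on the alkoxyphosphonium ion, remote from the stereocentre.

**Step 3**
Reactants: 4 (3S)-6-iodo-3-methylhex-1-ene; 5 vinylboronic acid pinacol ester (2-ethenyl-4,4,5,5-tetramethyl-1,3,2-dioxaborolane)
Product: 6 2-[(1E,3S)-6-iodo-3-methylhex-1-en-1-yl]-4,4,5,5-tetramethyl-1,3,2-dioxaborolane
Conditions: 5 (3 equiv), Hoveyda–Grubbs II (5 mol %), CH2Cl2, 40 °C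
Reagents that add atoms: none
Why: olefin cross-metathesis of the only alkene in 4 with the vinylboronate should give the E alkenylboronate, favoured by the bulk of the boryl group and the allylic branch; the boron-bearing carbon (the future C5) comes from 5.

**Step 4**
Reactants: 7 6-methylhept-5-en-2-one
Product: 9 6-methylhepta-1,5-dien-2-yl trifluoromethanesulfonate, via lithium dienolate 8 (not isolated)
Conditions: LDA, THF, −78 °C; PhNTf2, −78 → 0 °C
Reagents that add atoms: N-phenylbis(trifluoromethanesulfonimide), O=S(=O)(N(c1ccccc1)S(=O)(=O)C(F)(F)F)C(F)(F)F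
Why: kinetic deprotonation at the methyl group and O-triflation of the enolate should give the 2-triflyloxy-1-alkene; minor internal enol triflates are removed by chromatography.

**Step 5**
Reactants: 9 6-methylhepta-1,5-dien-2-yl trifluoromethanesulfonate
Product: 10 (5E)-7-hydroxy-6-methylhepta-1,5-dien-2-yl trifluoromethanesulfonate
Conditions: SeO2 (0.3 equiv), t-BuOOH (2 equiv), salicylic acid (0.1 equiv), CH2Cl2, 0 °C → rt
Reagents that add atoms: selenium dioxide, O=[Se]=O (catalytic oxygen carrier); tert-butyl hydroperoxide, CC(C)(C)OO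
Why: catalytic SeO2 allylic oxidation (ene reaction, then [2,3]-shift) should oxidise the E methyl group of the trisubstituted alkene, and the electron-poor enol triflate alkene should not react.

**Step 6**
Reactants: 10 (5E)-7-hydroxy-6-methylhepta-1,5-dien-2-yl trifluoromethanesulfonate
Product: 11 (5E)-7-bromo-6-methylhepta-1,5-dien-2-yl trifluoromethanesulfonate
Conditions: CBr4, PPh3, CH2Cl2, −20 → 0 °C
Reagents that add atoms: carbon tetrabromide, BrC(Br)(Br)Br
Why: Appel bromination of the primary allylic alcohol at low temperature should proceed by direct SN2 without allylic transposition or loss of the E geometry.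

**Step 7**
Reactants: 11 (5E)-7-bromo-6-methylhepta-1,5-dien-2-yl trifluoromethanesulfonate; 12 3-acetylfuran [1-(furan-3-yl)ethan-1-one]
Product: 14 (5E)-9-(furan-3-yl)-6-methyl-9-oxonona-1,5-dien-2-yl trifluoromethanesulfonate, via lithium furyl enolate 13 (not isolated)
Conditions: 12 (2 equiv), LDA, THF, −78 °C; then 11, DMPU, −78 → −20 °C
Reagents that add atoms: none
Why: SN2 alkylation of the methyl ketone enolate with the primary allylic bromide should give the furyl ketone; excess enolate limits dialkylation and the vinyl triflate is inert to it at low temperature.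

**Step 8**
Reactants: 14 (5E)-9-(furan-3-yl)-6-methyl-9-oxonona-1,5-dien-2-yl trifluoromethanesulfonate
Product: 15 (5E)-8-[2-(furan-3-yl)-1,3-dioxolan-2-yl]-6-methylocta-1,5-dien-2-yl trifluoromethanesulfonate
Conditions: (Me3SiOCH2)2, Me3SiOTf (5 mol %), CH2Cl2, −78 → −20 °C; pyridine quench
Reagents that add atoms: 1,2-bis(trimethylsilyloxy)ethane, C[Si](C)(C)OCCO[Si](C)(C)C
Why: aprotic silyl-triflate-catalysed ketalisation should mask the ketone for steps 11 and 12 without protic acid, so the alkenes do not migrate.

**Step 9**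
Reactants: 6 2-[(1E,3S)-6-iodo-3-methylhex-1-en-1-yl]-4,4,5,5-tetramethyl-1,3,2-dioxaborolane; 15 (5E)-8-[2-(furan-3-yl)-1,3-dioxolan-2-yl]-6-methylocta-1,5-dien-2-yl trifluoromethanesulfonate
Product: 17 2-[(1E,3S,10E)-13-[2-(furan-3-yl)-1,3-dioxolan-2-yl]-3,11-dimethyl-7-methylidenetrideca-1,10-dien-1-yl]-4,4,5,5-tetramethyl-1,3,2-dioxaborolane, via alkylzinc iodide 16 (not isolated)
Conditions: 6, Zn dust, LiCl, THF, 40 °C; then 15, Pd(PPh3)4 (5 mol %), THF, 50 °C
Reagents that add atoms: none
Why: Negishi sp3–sp2 coupling of the primary alkylzinc with the alkenyl triflate should form the 1,1-disubstituted alkene; without base the alkenylboronate does not transmetalate to palladium.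

**Step 10**
Reactants: 18 1-propynyllithium
Product: 20 methyl(trimethylsilyl)ketene [2-(trimethylsilyl)prop-1-en-1-one], via lithium propynolate 19 (not isolated)
Conditions: t-BuOOH, LiHMDS, THF, −78 °C; 18, −78 → 0 °C; Me3SiCl (2.2 equiv), −78 °C → rt; distillation
Reagents that add atoms: tert-butyl hydroperoxide, CC(C)(C)OO; chlorotrimethylsilane, C[Si](C)(C)Cl
Why: oxygenation of the lithium acetylide by lithium tert-butyl peroxide should give the ynolate, which a small silyl chloride silylates on carbon to give a distillable silylketene that does not dimerise.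

**Step 11**
Reactants: 17 (alkenylboronate from step 9); 21 phenyl chloroformate
Product: 24 phenyl (1E,3S,10E)-13-[2-(furan-3-yl)-1,3-dioxolan-2-yl]-3,11-dimethyl-7-methylidenetrideca-1,10-dien-1-yl carbonate, via enol borate 22 (not isolated), via lithium enolate 23 (not isolated)
Conditions: Me3NO (anhydrous), THF, 0 °C → rt; MeLi, −78 °C; 21, −78 → −20 °C
Reagents that add atoms: trimethylamine N-oxide, C[N+](C)(C)[O-]
Why: amine-oxide oxidation moves the alkenyl group from boron to oxygen with retention at the sp2 carbon, MeLi releases the E lithium enolate from the borate through an ate complex, and the hard chloroformate should acylate it on oxygen (alkenylboronate oxidation, then enolate O-acylation).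

**Step 12**
Reactants: 24 (enol phenyl carbonate from step 11); 20 methyl(trimethylsilyl)ketene
Product: 28 (5E)-5-[(2S,9E)-12-[2-(furan-3-yl)-1,3-dioxolan-2-yl]-2,10-dimethyl-6-methylidenedodec-9-en-1-ylidene]-4-hydroxy-3-methylfuran-2(5H)-one, via α-lithio enol carbonate 25 (not isolated), via lithium silyl enolate 26 (not isolated), via C-silyl furandione 27 (not isolated)
Conditions: LiTMP (1.1 equiv), THF, −95 °C, 10 min; 20 (1.3 equiv), −95 → 0 °C; AcOH, then H2O
Reagents that add atoms: none
Why: Proposed new method: the carbonate C=O directs LiTMP to the vinylic C5–H, the configurationally stable α-lithio enol carbonate 25 (an acyl-anion equivalent at C5) adds to the C=O carbon of 20 to form C4–C5 and the α-silyl enolate 26, the enolate carbon attacks the carbonate carbon C2 with loss of phenoxide to form C2–C3, and the phenoxide then removes the C3 silyl group from 27 to leave the lithium tetronate. The closest known reaction types are α-lithiation and acylation of enol carbamates, addition of organolithiums to silylketenes, and Dieckmann-type C-acylation of a ketone enolate by a neighbouring carbonate or ester as in tetronic acid and 4-hydroxycoumarin syntheses; their combination on an enol aryl carbonate is untested. The furanone ring closes by 5-exo-trig attack of the enolate carbon on the carbonate carbonyl. No stereocentre is made (C3 of 27 is erased on desilylation), the existing one is not α to any carbonyl, and the E geometry follows from retention at sp2 C5 in both the lithiation and the addition. The step needs lithiation at C5 and not at the phenyl or furan ring, and C- and not O-acylation of 26: the first should be secured by the five-membered C=O···Li chelate and the higher acidity of the oxygen-bearing vinylic C–H, the second by the E geometry, because the sec-alkyl group cis to C4 turns the bulky C3 terminus toward O1 and C2. The silyl group keeps C3 free of acidic hydrogen until the ring is closed, so an enolate formed by reversible ring opening cannot scramble the double bond by proton transfer.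

**Step 13**
Reactants: 28 (dioxolane-protected tetronic acid from step 12)
Product: 29 (5E)-5-[(2S,9E)-13-(furan-3-yl)-2,10-dimethyl-6-methylidene-13-oxotridec-9-en-1-ylidene]-4-hydroxy-3-methylfuran-2(5H)-one (target)
Conditions: PPTS (0.2 equiv), acetone/H2O, rt, dark
Reagents that add atoms: water, O
Why: mild acid should hydrolyse the 2-furyl-1,3-dioxolane through a furan-stabilised oxocarbenium ion while the tetronic acid, the E exocyclic alkene and the other alkenes persist (acetal hydrolysis).

**Compound list**
1 | (S)-β-citronellene, (3S)-3,7-dimethylocta-1,6-diene | CC(C)=CCC[C@H](C)C=C | starting material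
2 | (4S)-4-methylhex-5-enal | O=CCC[C@H](C)C=C | intermediate
3 | (4S)-4-methylhex-5-en-1-ol | OCCC[C@H](C)C=C | intermediate
4 | (3S)-6-iodo-3-methylhex-1-ene | ICCC[C@H](C)C=C | intermediate
5 | vinylboronic acid pinacol ester | C=CB1OC(C)(C)C(C)(C)O1 | starting material
6 | 2-[(1E,3S)-6-iodo-3-methylhex-1-en-1-yl]-4,4,5,5-tetramethyl-1,3,2-dioxaborolane | ICCC[C@H](C)/C=C/B1OC(C)(C)C(C)(C)O1 | intermediate
7 | 6-methylhept-5-en-2-one | CC(C)=CCCC(C)=O | starting material
8 | lithium 6-methylhepta-1,5-dien-2-olate | CC(C)=CCCC(=C)O[Li] | intermediate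
9 | 6-methylhepta-1,5-dien-2-yl trifluoromethanesulfonate | CC(C)=CCCC(=C)OS(=O)(=O)C(F)(F)F | intermediate
10 | (5E)-7-hydroxy-6-methylhepta-1,5-dien-2-yl trifluoromethanesulfonate | OC/C(C)=C/CCC(=C)OS(=O)(=O)C(F)(F)F | intermediate
11 | (5E)-7-bromo-6-methylhepta-1,5-dien-2-yl trifluoromethanesulfonate | BrC/C(C)=C/CCC(=C)OS(=O)(=O)C(F)(F)F | intermediate
12 | 3-acetylfuran, 1-(furan-3-yl)ethan-1-one | CC(=O)c1ccoc1 | starting material
13 | lithium 1-(furan-3-yl)ethen-1-olate | C=C(O[Li])c1ccoc1 | intermediate
14 | (5E)-9-(furan-3-yl)-6-methyl-9-oxonona-1,5-dien-2-yl trifluoromethanesulfonate | O=C(CC/C(C)=C/CCC(=C)OS(=O)(=O)C(F)(F)F)c1ccoc1 | intermediate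
15 | (5E)-8-[2-(furan-3-yl)-1,3-dioxolan-2-yl]-6-methylocta-1,5-dien-2-yl trifluoromethanesulfonate | C=C(CC/C=C(\C)CCC1(c2ccoc2)OCCO1)OS(=O)(=O)C(F)(F)F | intermediate
16 | [(4S,5E)-4-methyl-6-(4,4,5,5-tetramethyl-1,3,2-dioxaborolan-2-yl)hex-5-en-1-yl]zinc iodide | I[Zn]CCC[C@H](C)/C=C/B1OC(C)(C)C(C)(C)O1 | intermediate
17 | 2-[(1E,3S,10E)-13-[2-(furan-3-yl)-1,3-dioxolan-2-yl]-3,11-dimethyl-7-methylidenetrideca-1,10-dien-1-yl]-4,4,5,5-tetramethyl-1,3,2-dioxaborolane | C=C(CC/C=C(\C)CCC1(c2ccoc2)OCCO1)CCC[C@H](C)/C=C/B1OC(C)(C)C(C)(C)O1 | intermediate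
18 | 1-propynyllithium | CC#C[Li] | starting material
19 | lithium prop-1-yn-1-olate | CC#CO[Li] | intermediate
20 | methyl(trimethylsilyl)ketene, 2-(trimethylsilyl)prop-1-en-1-one | CC(=C=O)[Si](C)(C)C | intermediate
21 | phenyl chloroformate | O=C(Cl)Oc1ccccc1 | starting material
22 | enol borate: 2-{[(1E,3S,10E)-13-[2-(furan-3-yl)-1,3-dioxolan-2-yl]-3,11-dimethyl-7-methylidenetrideca-1,10-dien-1-yl]oxy}-4,4,5,5-tetramethyl-1,3,2-dioxaborolane | C=C(CC/C=C(\C)CCC1(c2ccoc2)OCCO1)CCC[C@H](C)/C=C/OB1OC(C)(C)C(C)(C)O1 | intermediate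
23 | lithium (1E,3S,10E)-13-[2-(furan-3-yl)-1,3-dioxolan-2-yl]-3,11-dimethyl-7-methylidenetrideca-1,10-dien-1-olate | C=C(CC/C=C(\C)CCC1(c2ccoc2)OCCO1)CCC[C@H](C)/C=C/O[Li] | intermediate
24 | phenyl (1E,3S,10E)-13-[2-(furan-3-yl)-1,3-dioxolan-2-yl]-3,11-dimethyl-7-methylidenetrideca-1,10-dien-1-yl carbonate | C=C(CC/C=C(\C)CCC1(c2ccoc2)OCCO1)CCC[C@H](C)/C=C/OC(=O)Oc1ccccc1 | intermediate
25 | 1-lithio derivative of 24 (Li on the O-bearing alkene carbon, cis to the sec-alkyl group) | C=C(CC/C=C(\C)CCC1(c2ccoc2)OCCO1)CCC[C@H](C)/C=C(/OC(=O)Oc1ccccc1)[Li] | intermediate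
26 | lithium α-silyl enolate: adduct of 25 to the ketene C=O, carbonate intact | C=C(CC/C=C(\C)CCC1(c2ccoc2)OCCO1)CCC[C@H](C)/C=C(/OC(=O)Oc1ccccc1)C(O[Li])=C(C)[Si](C)(C)C | intermediate
27 | (5E)-5-ylidene-3-methyl-3-(trimethylsilyl)furan-2,4(3H,5H)-dione with the side chain of 28 (C3 epimers) | C=C(CC/C=C(\C)CCC1(c2ccoc2)OCCO1)CCC[C@H](C)/C=C1/OC(=O)C(C)([Si](C)(C)C)C1=O | intermediate
28 | (5E)-5-[(2S,9E)-12-[2-(furan-3-yl)-1,3-dioxolan-2-yl]-2,10-dimethyl-6-methylidenedodec-9-en-1-ylidene]-4-hydroxy-3-methylfuran-2(5H)-one | C=C(CC/C=C(\C)CCC1(c2ccoc2)OCCO1)CCC[C@H](C)/C=C1/OC(=O)C(C)=C1O | intermediate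
29 | (5E)-5-[(2S,9E)-13-(furan-3-yl)-2,10-dimethyl-6-methylidene-13-oxotridec-9-en-1-ylidene]-4-hydroxy-3-methylfuran-2(5H)-one | C=C(CC/C=C(\C)CCC(=O)c1ccoc1)CCC[C@H](C)/C=C1/OC(=O)C(C)=C1O | target

**Totals**
Total steps: 13. Longest linear sequence: 9 steps (from 7: steps 4–9, 11, 12, 13).

**Steps most likely to fail**

1. Step 12 (proposed method). The lithiated enol carbonate may decompose before the ketene arrives, by shift of the carbonate carbon from oxygen to carbon, α-elimination to the terminal alkyne, or attack on the carbonate of a second molecule. LiTMP may instead metalate the phenyl or furan ring, or the enolate may be acylated on oxygen. Each of these would stop ring formation or erase the geometry. The fallback uses known tetronate aldol chemistry and then double-bond isomerisation; it sets out from 4 (with 15 as coupling partner) and rejoins at 28. Ozonolysis of the vinyl group of 4 (O3, CH2Cl2, −78 °C; PPh3) should give (2S)-5-iodo-2-methylpentanal F1. Addition of the C5 lithium anion of the known building block 4-methoxy-3-methylfuran-2(5H)-one (LDA, THF, −78 °C) should give the aldol 5-[(2S)-1-hydroxy-5-iodo-2-methylpentyl]-4-methoxy-3-methylfuran-2(5H)-one F2 as a diastereomer mixture. Mesylation and DBU elimination should give (5Z)-5-[(2S)-5-iodo-2-methylpentylidene]-4-methoxy-3-methylfuran-2(5H)-one F3. Zinc insertion and Negishi coupling with 15 as in step 9 should give the full-chain (5Z)-methyl tetronate F4. O-Demethylation with LiCl in DMSO should give the (5Z)-isomer of 28 F5. Irradiation to a photostationary Z/E mixture and chromatographic separation, with recycling of F5, should give 28.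

2. Step 11. The enolate may be released incompletely from boron, or be acylated on carbon, or be protonated and ketonised, which would erode the E geometry. The fallback sets out from 17 and rejoins at 24. KHF2 should convert 17 into the potassium alkenyltrifluoroborate F6. Copper(II)-promoted oxidative C–O coupling with acetate (Chan–Lam type, retention at the sp2 carbon) should give the (E)-enol acetate F7. Two equivalents of MeLi should cleave F7 to the boron-free lithium enolate 23, which is acylated with 21 as in step 11 to give 24.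

3. Step 9. Zinc insertion or the palladium cycle may consume the alkenyl–boron bond (boron–zinc exchange, protodeboronation, Suzuki-type self-coupling with the triflate), or β-hydride elimination in the alkyl–palladium intermediate may give isomerised products. The fallback sets out from 4 and 15 and rejoins at 17. The boron-free iodide 4 is converted into its alkylzinc iodide and coupled with 15 under the same Pd catalysis to give the terminal triene 2-(furan-3-yl)-2-[(3E,11S)-3,11-dimethyl-7-methylidenetrideca-3,12-dien-1-yl]-1,3-dioxolane F8. A Pd-catalysed boryl-Heck reaction with B-chlorocatecholborane and Et3N should borylate the monosubstituted vinyl group E-selectively to give the catechol alkenylboronate F9, and exchange with pinacol should give 17.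

**Further compounds**
F1 | step 12 | (2S)-5-iodo-2-methylpentanal | ICCC[C@H](C)C=O
F2 | step 12 | 5-[(2S)-1-hydroxy-5-iodo-2-methylpentyl]-4-methoxy-3-methylfuran-2(5H)-one | ICCC[C@H](C)C(O)C1OC(=O)C(C)=C1OC
F3 | step 12 | (5Z)-5-[(2S)-5-iodo-2-methylpentylidene]-4-methoxy-3-methylfuran-2(5H)-one | ICCC[C@H](C)/C=C1\OC(=O)C(C)=C1OC
F4 | step 12 | (5Z)-5-[(2S,9E)-12-[2-(furan-3-yl)-1,3-dioxolan-2-yl]-2,10-dimethyl-6-methylidenedodec-9-en-1-ylidene]-4-methoxy-3-methylfuran-2(5H)-one | C=C(CC/C=C(\C)CCC1(c2ccoc2)OCCO1)CCC[C@H](C)/C=C1\OC(=O)C(C)=C1OC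
F5 | step 12 | (5Z)-5-[(2S,9E)-12-[2-(furan-3-yl)-1,3-dioxolan-2-yl]-2,10-dimethyl-6-methylidenedodec-9-en-1-ylidene]-4-hydroxy-3-methylfuran-2(5H)-one | C=C(CC/C=C(\C)CCC1(c2ccoc2)OCCO1)CCC[C@H](C)/C=C1\OC(=O)C(C)=C1O
F6 | step 11 | potassium [(1E,3S,10E)-13-[2-(furan-3-yl)-1,3-dioxolan-2-yl]-3,11-dimethyl-7-methylidenetrideca-1,10-dien-1-yl]trifluoroborate | C=C(CC/C=C(\C)CCC1(c2ccoc2)OCCO1)CCC[C@H](C)/C=C/[B-](F)(F)F.[K+]
F7 | step 11 | (1E,3S,10E)-13-[2-(furan-3-yl)-1,3-dioxolan-2-yl]-3,11-dimethyl-7-methylidenetrideca-1,10-dien-1-yl acetate | C=C(CC/C=C(\C)CCC1(c2ccoc2)OCCO1)CCC[C@H](C)/C=C/OC(C)=O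
F8 | step 9 | 2-(furan-3-yl)-2-[(3E,11S)-3,11-dimethyl-7-methylidenetrideca-3,12-dien-1-yl]-1,3-dioxolane | C=C(CC/C=C(\C)CCC1(c2ccoc2)OCCO1)CCC[C@H](C)C=C
F9 | step 9 | 2-[(1E,3S,10E)-13-[2-(furan-3-yl)-1,3-dioxolan-2-yl]-3,11-dimethyl-7-methylidenetrideca-1,10-dien-1-yl]-1,3,2-benzodioxaborole | C=C(CC/C=C(\C)CCC1(c2ccoc2)OCCO1)CCC[C@H](C)/C=C/B1Oc2ccccc2O1
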